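**Retrosynthetic overview**
- The aryl ester C–O bond is cut last-but-two: a bicyclic diol (C15) and a benzyl-protected isovanilloyl chloride (C15) are joined late, then an OH-directed epoxidation and a hydrogenolysis finish the target.
- The syn-1,3-diol comes from a cycloheptenone by bulky-hydride reduction, OH-directed epoxidation and hydride opening; the seven-membered ring is closed by ring-closing metathesis (C5=C6).
- The cyclopentene carries C3a, C8a and C8 before ring closure: Ireland–Claisen rearrangement of (S)-cyclopent-2-enyl isovalerate, allylic oxidation, anti conjugate methallylation, enol triflate and Negishi methylation.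
- The aryl fragment is built from catechol: mono-methylation, acetate-controlled bromination para to OMe, benzyl swap, Br/Li exchange–CO2, acid chloride.
- Ring order: cyclopentene (present from the start) → cycloheptene (metathesis) → oxirane (last ring).

Assumption: bicyclic compounds carry azulene locants (C1–C3, C3a, C4–C8, C8a; α = the face of the target's ring oxygens), and LDA, MeZnCl and the Grignard reagents are bought as solutions.

**Step 1**
Reactants: 1 cyclopentene oxide (meso 6-oxabicyclo[3.1.0]hexane); 2 3-methylbutanoyl chloride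
Product: 4 (1S)-cyclopent-2-en-1-yl 3-methylbutanoate, via lithium (1S)-cyclopent-2-en-1-olate 3 (not isolated)
Conditions: chiral lithium amide (2-azanorbornylmethyl-pyrrolidine diamine, 5 mol %, enantiomer giving the S alkoxide), LDA (1.5 equiv), DBU, THF, 0 °C; then 2 (excess), 0 °C → rt
Reagents that add atoms: none
Why: Enantioselective epoxide-to-allylic-alcohol rearrangement (syn β-elimination by a chiral lithium amide that distinguishes the enantiotopic C–H bonds of the meso epoxide) sets the S carbinol centre, and the alkoxide is O-acylated in the same pot because the free alcohol is volatile and water-soluble.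

**Step 2**
Reactants: 4
Product: 7 (2S)-2-[(1R)-cyclopent-2-en-1-yl]-3-methylbutanoic acid, via silyl ketene acetal 5 (not isolated), via trimethylsilyl ester 6 (not isolated)
Conditions: LDA, THF–DMPU (4:1), −78 °C; TMSCl; → rt, then 50 °C; aq. HCl
Reagents that add atoms: none
Why: Ireland–Claisen [3,3] rearrangement, in which the Z(O)-enolate formed in THF–DMPU gives the ketene acetal with i-Pr cis to OSi, which reacts suprafacially on the oxygen-bearing ring face through the boat-like transition state favoured for cycloalkenyl esters, transferring the carbinol chirality to the ring carbon (R) and setting the α-carbon (S).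

**Step 3**
Reactants: 7
Product: 9 (2S)-2-[(1R)-cyclopent-2-en-1-yl]-N-methoxy-N,3-dimethylbutanamide, via acyl imidazole 8 (not isolated)
Conditions: CDI, DCM, rt; then MeNH(OMe)·HCl, rt → 40 °C
Reagents that add atoms: N,O-dimethylhydroxylamine hydrochloride (CNOC.Cl)
Why: Weinreb amide formation through the acyl imidazole needs no strong base, so the α-centre is not epimerised, and the minor C2 epimer from step 2 is removed here by chromatography.

**Step 4**
Reactants: 9
Product: 10 (2S)-N-methoxy-N,3-dimethyl-2-[(1R)-4-oxocyclopent-2-en-1-yl]butanamide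
Conditions: Rh2(cap)4 (1 mol %), t-BuOOH (70 % aq., 5 equiv), K2CO3 (0.5 equiv), DCM, rt
Reagents that add atoms: tert-butyl hydroperoxide (CC(C)(C)OO)
Why: Rhodium-catalysed radical allylic C–H oxidation attacks the unhindered ring CH2 and not the congested tertiary allylic C–H, and oxygen ends at the allyl terminus remote from the bulky side chain, giving the 4-substituted cyclopent-2-enone with both stereocentres untouched.

**Step 5**
Reactants: 10
Product: 12 (3S,4R)-4-{(2S)-1-[methoxy(methyl)amino]-3-methyl-1-oxobutan-2-yl}-3-(2-methylprop-2-en-1-yl)cyclopent-1-en-1-yl trifluoromethanesulfonate, via trimethylsilyl enol ether 11 (not isolated)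
Conditions: 2-methylallylMgCl (slow addition), CuBr·SMe2 (20 mol %), LiCl, TMSCl, THF, −78 °C; non-aqueous work-up; then CsF, PhNTf2, DME, rt
Reagents that add atoms: 2-methylallylmagnesium chloride (CC(=C)C[Mg]Cl); N-phenylbis(trifluoromethanesulfonimide) (O=S(=O)(N(c1ccccc1)S(=O)(=O)C(F)(F)F)C(F)(F)F)
Why: Copper-catalysed, TMSCl-accelerated conjugate addition places the methallyl group anti to the neighbouring ring substituent (the usual trans selectivity of 4-substituted cyclopentenones, new centre S), and the regiodefined silyl enol ether is unmasked by fluoride and O-triflated, which fixes the position of the future C2=C3 bond.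

**Step 6**
Reactants: 12
Product: 13 (2S)-N-methoxy-N,3-dimethyl-2-[(1R,2S)-4-methyl-2-(2-methylprop-2-en-1-yl)cyclopent-3-en-1-yl]butanamide
Conditions: MeZnCl (2 equiv), Pd(PPh3)4 (5 mol %), THF, 50 °C
Reagents that add atoms: methylzinc chloride (C[Zn]Cl)
Why: Negishi cross-coupling of the alkenyl triflate installs the vinylic methyl group without moving the double bond, and the organozinc tolerates the Weinreb amide and the isolated alkenes.

**Step 7**
Reactants: 13
Product: 14 (4S)-5-methyl-4-[(1R,2S)-4-methyl-2-(2-methylprop-2-en-1-yl)cyclopent-3-en-1-yl]hex-1-en-3-one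
Conditions: vinylMgBr (3 equiv), THF, 0 °C → rt; inverse quench into cold 1 M HCl
Reagents that add atoms: vinylmagnesium bromide (C=C[Mg]Br)
Why: Weinreb ketone synthesis, in which the stable magnesium chelate prevents over-addition and the acidic inverse quench keeps the liberated amine from adding to the vinyl ketone.

**Step 8**
Reactants: 14
Product: 15 (3aS,8S,8aR)-2,5-dimethyl-8-(propan-2-yl)-3a,4,8,8a-tetrahydroazulen-7(1H)-one (trans-fused, H-3a β, H-8a α)
Conditions: Hoveyda–Grubbs II (10 mol %), toluene (2 mM), 80 °C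
Reagents that add atoms: none
Why: Ring-closing metathesis between the enone vinyl group and the 1,1-disubstituted methallyl alkene closes the seven-membered ring while the trisubstituted cyclopentene alkene stays inert, and C8 sits in its thermodynamically preferred pseudo-equatorial orientation next to the ketone.

**Step 9**
Reactants: 15
Product: 16 (3aS,7S,8S,8aR)-2,5-dimethyl-8-(propan-2-yl)-1,3a,4,7,8,8a-hexahydroazulen-7-ol (7α-OH, cis to 8α-i-Pr)
Conditions: L-Selectride (1.2 equiv), THF, −78 °C; H2O quench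
Reagents that add atoms: none
Why: 1,2-Reduction of the β-substituted enone by the bulky hydride occurs by equatorial attack on the β face (the α face is screened by axial H-8a), giving the pseudo-axial 7α-alcohol cis to the isopropyl group.

**Step 10**
Reactants: 16
Product: 17 (3aS,5R,6S,7S,8S,8aR)-5,6-epoxy-2,5-dimethyl-8-(propan-2-yl)-1,3a,4,5,6,7,8,8a-octahydroazulen-7-ol (α-epoxide, cis to OH)
Conditions: VO(acac)2 (5 mol %), t-BuOOH (1.5 equiv, decane), DCM, 0 °C → rt
Reagents that add atoms: tert-butyl hydroperoxide (CC(C)(C)OO)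
Why: Vanadium-catalysed hydroxyl-directed epoxidation delivers oxygen syn to the pseudo-axial allylic OH and is chemoselective for the allylic alkene over the isolated C2=C3 bond, which sets C5 and C6.

**Step 11**
Reactants: 17
Product: 18 (3aS,5R,7R,8S,8aR)-2,5-dimethyl-8-(propan-2-yl)-1,3a,4,5,6,7,8,8a-octahydroazulene-5,7-diol (5α-OH, 5β-Me, 7α-OH)
Conditions: LiAlH4, THF, 0 → 40 °C; Fieser work-up
Reagents that add atoms: none
Why: Hydride opens the trisubstituted epoxide by SN2 attack at the secondary carbon C6, as with 1-methylcyclohexene oxide, so the C5–O bond and its configuration are kept and the cis-1,3-diol results.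

**Step 12**
Reactants: 19 catechol (benzene-1,2-diol)
Product: 20 2-methoxyphenol
Conditions: MeI (1.0 equiv), K2CO3, acetone, reflux; separate from dimethyl ether and catechol
Reagents that add atoms: iodomethane (CI)
Why: Williamson mono-O-methylation with one equivalent of electrophile, the second OH being less acidic once the first is alkylated.

**Step 13**
Reactants: 20
Product: 21 2-methoxyphenyl acetate
Conditions: Ac2O, pyridine, cat. DMAP, DCM, rt
Reagents that add atoms: acetic anhydride (CC(=O)OC(C)=O)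
Why: O-Acetylation turns the phenol into a weaker donor than the methoxy group, so the next electrophilic substitution is directed by OMe.

**Step 14**
Reactants: 21
Product: 22 5-bromo-2-methoxyphenyl acetate
Conditions: NBS, MeCN, rt
Reagents that add atoms: N-bromosuccinimide (O=C1CCC(=O)N1Br)
Why: Electrophilic aromatic bromination goes para to the stronger donor OMe, which places bromine at the future carboxyl position.

**Step 15**
Reactants: 22
Product: 23 5-bromo-2-methoxyphenol
Conditions: K2CO3 (cat.), MeOH, rt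
Reagents that add atoms: none
Why: Base-catalysed methanolysis removes the aryl acetate, which is not compatible with the later organolithium step.

**Step 16**
Reactants: 23
Product: 24 2-(benzyloxy)-4-bromo-1-methoxybenzene
Conditions: BnBr, K2CO3, DMF, rt
Reagents that add atoms: benzyl bromide (BrCc1ccccc1)
Why: Williamson benzylation gives a phenol protecting group that survives butyllithium and acylation and is later removed under neutral conditions.

**Step 17**
Reactants: 24
Product: 26 3-(benzyloxy)-4-methoxybenzoic acid, via aryllithium 25 (not isolated)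
Conditions: n-BuLi, THF, −78 °C; CO2 (g); aq. HCl
Reagents that add atoms: carbon dioxide (O=C=O)
Why: Bromine–lithium exchange is fast at −78 °C and the aryllithium is carboxylated before benzylic deprotonation can compete.

**Step 18**
Reactants: 26
Product: 27 3-(benzyloxy)-4-methoxybenzoyl chloride
Conditions: (COCl)2, cat. DMF, DCM, 0 °C → rt
Reagents that add atoms: oxalyl chloride (O=C(Cl)C(=O)Cl)
Why: Vilsmeier-catalysed acid chloride formation gives an acylating agent strong enough for the hindered secondary alcohol.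

**Step 19**
Reactants: 18; 27
Product: 28 (3aS,5R,7R,8S,8aR)-5-hydroxy-2,5-dimethyl-8-(propan-2-yl)-1,3a,4,5,6,7,8,8a-octahydroazulen-7-yl 3-(benzyloxy)-4-methoxybenzoate
Conditions: Et3N, DMAP (0.5 equiv), DCM, 0 → 40 °C
Reagents that add atoms: none
Why: DMAP-catalysed acylation by the acid chloride is chemoselective for the secondary 7-OH over the tertiary 5-OH and keeps the configuration at C7.

**Step 20**
Reactants: 28
Product: 29 (2R,3S,3aS,5R,7R,8S,8aR)-2,3-epoxy-5-hydroxy-2,5-dimethyl-8-(propan-2-yl)decahydroazulen-7-yl 3-(benzyloxy)-4-methoxybenzoate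
Conditions: VO(acac)2 (10 mol %), t-BuOOH (2 equiv), toluene, rt → 40 °C
Reagents that add atoms: tert-butyl hydroperoxide (CC(C)(C)OO)
Why: Hydroxyl-directed vanadium epoxidation, in which the tertiary 5α-OH (bishomoallylic to C2=C3) delivers the peroxide oxygen to the α face of the only remaining alkene and sets C2 (R) and C3 (S).

**Step 21**
Reactants: 29
Product: 30 (2R,3S,3aS,5R,7R,8S,8aR)-2,3-epoxy-5-hydroxy-2,5-dimethyl-8-(propan-2-yl)decahydroazulen-7-yl 3-hydroxy-4-methoxybenzoate
Conditions: H2 (1 atm), 10 % Pd/C, EtOAc, rt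
Reagents that add atoms: none
Why: Hydrogenolysis of the benzyl aryl ether is neutral and, with no alkene left, spares the non-benzylic epoxide, the tertiary alcohol and the aryl ester.

**Compound list**
1 | cyclopentene oxide (meso) | C1C[C@@H]2O[C@@H]2C1 | starting material
2 | 3-methylbutanoyl chloride | CC(C)CC(=O)Cl | starting material
3 | lithium (1S)-cyclopent-2-en-1-olate | [Li+].[O-][C@@H]1C=CCC1 | intermediate
4 | (1S)-cyclopent-2-en-1-yl 3-methylbutanoate | CC(C)CC(=O)O[C@@H]1C=CCC1 | intermediate
5 | trimethyl{[(1Z)-1-[(1S)-cyclopent-2-en-1-yloxy]-3-methylbut-1-en-1-yl]oxy}silane | CC(C)/C=C(\O[Si](C)(C)C)O[C@@H]1C=CCC1 | intermediate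
6 | trimethylsilyl (2S)-2-[(1R)-cyclopent-2-en-1-yl]-3-methylbutanoate | C[Si](C)(C)OC(=O)[C@@H](C(C)C)[C@H]1C=CCC1 | intermediate
7 | (2S)-2-[(1R)-cyclopent-2-en-1-yl]-3-methylbutanoic acid | OC(=O)[C@@H](C(C)C)[C@H]1C=CCC1 | intermediate
8 | (2S)-2-[(1R)-cyclopent-2-en-1-yl]-1-(1H-imidazol-1-yl)-3-methylbutan-1-one | O=C(n1ccnc1)[C@@H](C(C)C)[C@H]1C=CCC1 | intermediate
9 | (2S)-2-[(1R)-cyclopent-2-en-1-yl]-N-methoxy-N,3-dimethylbutanamide | CON(C)C(=O)[C@@H](C(C)C)[C@H]1C=CCC1 | intermediate
10 | (2S)-N-methoxy-N,3-dimethyl-2-[(1R)-4-oxocyclopent-2-en-1-yl]butanamide | CON(C)C(=O)[C@@H](C(C)C)[C@H]1C=CC(=O)C1 | intermediate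
11 | (2S)-N-methoxy-N,3-dimethyl-2-[(1R,2S)-2-(2-methylprop-2-en-1-yl)-4-(trimethylsilyloxy)cyclopent-3-en-1-yl]butanamide | CON(C)C(=O)[C@@H](C(C)C)[C@@H]1CC(O[Si](C)(C)C)=C[C@H]1CC(C)=C | intermediate
12 | (3S,4R)-4-{(2S)-1-[methoxy(methyl)amino]-3-methyl-1-oxobutan-2-yl}-3-(2-methylprop-2-en-1-yl)cyclopent-1-en-1-yl trifluoromethanesulfonate | CON(C)C(=O)[C@@H](C(C)C)[C@@H]1CC(OS(=O)(=O)C(F)(F)F)=C[C@H]1CC(C)=C | intermediate
13 | (2S)-N-methoxy-N,3-dimethyl-2-[(1R,2S)-4-methyl-2-(2-methylprop-2-en-1-yl)cyclopent-3-en-1-yl]butanamide | CON(C)C(=O)[C@@H](C(C)C)[C@@H]1CC(C)=C[C@H]1CC(C)=C | intermediate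
14 | (4S)-5-methyl-4-[(1R,2S)-4-methyl-2-(2-methylprop-2-en-1-yl)cyclopent-3-en-1-yl]hex-1-en-3-one | C=CC(=O)[C@@H](C(C)C)[C@@H]1CC(C)=C[C@H]1CC(C)=C | intermediate
15 | (3aS,8S,8aR)-2,5-dimethyl-8-(propan-2-yl)-3a,4,8,8a-tetrahydroazulen-7(1H)-one | O=C1C=C(C)C[C@H]2[C@@H](CC(C)=C2)[C@@H]1C(C)C | intermediate
16 | (3aS,7S,8S,8aR)-2,5-dimethyl-8-(propan-2-yl)-1,3a,4,7,8,8a-hexahydroazulen-7-ol | O[C@@H]1C=C(C)C[C@H]2[C@@H](CC(C)=C2)[C@@H]1C(C)C | intermediate
17 | (3aS,5R,6S,7S,8S,8aR)-5,6-epoxy-2,5-dimethyl-8-(propan-2-yl)-1,3a,4,5,6,7,8,8a-octahydroazulen-7-ol | O[C@@H]1[C@@H]3O[C@]3(C)C[C@H]2[C@@H](CC(C)=C2)[C@@H]1C(C)C | intermediate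
18 | (3aS,5R,7R,8S,8aR)-2,5-dimethyl-8-(propan-2-yl)-1,3a,4,5,6,7,8,8a-octahydroazulene-5,7-diol | O[C@@H]1C[C@](C)(O)C[C@H]2[C@@H](CC(C)=C2)[C@@H]1C(C)C | intermediate
19 | catechol | Oc1ccccc1O | starting material
20 | 2-methoxyphenol | COc1ccccc1O | intermediate
21 | 2-methoxyphenyl acetate | COc1ccccc1OC(C)=O | intermediate
22 | 5-bromo-2-methoxyphenyl acetate | COc1ccc(Br)cc1OC(C)=O | intermediate
23 | 5-bromo-2-methoxyphenol | COc1ccc(Br)cc1O | intermediate
24 | 2-(benzyloxy)-4-bromo-1-methoxybenzene | COc1ccc(Br)cc1OCc1ccccc1 | intermediate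
25 | [3-(benzyloxy)-4-methoxyphenyl]lithium | [Li]c1ccc(OC)c(OCc2ccccc2)c1 | intermediate
26 | 3-(benzyloxy)-4-methoxybenzoic acid | COc1ccc(C(=O)O)cc1OCc1ccccc1 | intermediate
27 | 3-(benzyloxy)-4-methoxybenzoyl chloride | COc1ccc(C(=O)Cl)cc1OCc1ccccc1 | intermediate
28 | (3aS,5R,7R,8S,8aR)-5-hydroxy-2,5-dimethyl-8-(propan-2-yl)-1,3a,4,5,6,7,8,8a-octahydroazulen-7-yl 3-(benzyloxy)-4-methoxybenzoate | COc1ccc(C(=O)O[C@@H]2C[C@](C)(O)C[C@H]3[C@@H](CC(C)=C3)[C@@H]2C(C)C)cc1OCc1ccccc1 | intermediate
29 | (2R,3S,3aS,5R,7R,8S,8aR)-2,3-epoxy-5-hydroxy-2,5-dimethyl-8-(propan-2-yl)decahydroazulen-7-yl 3-(benzyloxy)-4-methoxybenzoate | COc1ccc(C(=O)O[C@@H]2C[C@](C)(O)C[C@H]3[C@@H](C[C@@]4(C)O[C@@H]34)[C@@H]2C(C)C)cc1OCc1ccccc1 | intermediate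
30 | (2R,3S,3aS,5R,7R,8S,8aR)-2,3-epoxy-5-hydroxy-2,5-dimethyl-8-(propan-2-yl)decahydroazulen-7-yl 3-hydroxy-4-methoxybenzoate | COc1ccc(C(=O)O[C@@H]2C[C@](C)(O)C[C@H]3[C@@H](C[C@@]4(C)O[C@@H]34)[C@@H]2C(C)C)cc1O | target

**Totals**
Total step count: 21. Longest linear sequence: 14 steps (steps 1–11, then 19–21). The aryl branch (steps 12–18) runs in parallel and joins at step 19.

**Three steps most likely to fail**

Step 5 (conjugate methallylation and enolate capture). Allyl-type copper reagents can add 1,2, and the silyl enol ether to triflate exchange has to work beside a Weinreb amide. The fallback leaves from 10 and replaces the organocopper nucleophile by a Lewis-acid Hosomi–Sakurai addition. (2-Methylallyl)trimethylsilane with stoichiometric TBSOTf and 2,6-di-tert-butylpyridine in DCM at −78 °C adds anti to the ring substituent and leaves the regiodefined, chromatography-stable silyl enol ether (2S)-2-[(1R,2S)-4-(tert-butyldimethylsilyloxy)-2-(2-methylprop-2-en-1-yl)cyclopent-3-en-1-yl]-N-methoxy-N,3-dimethylbutanamide F1. F1 is then converted with CsF/PhNTf2 in DME into triflate 12, where the route is rejoined.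

Step 8 (metathesis of an electron-poor vinyl ketone with a 1,1-disubstituted alkene to a trans-fused seven-membered trisubstituted enone). The fallback closes the ring at the alcohol oxidation level and leaves from 13. DIBAL-H (THF, −78 °C) gives the aldehyde (2S)-3-methyl-2-[(1R,2S)-4-methyl-2-(2-methylprop-2-en-1-yl)cyclopent-3-en-1-yl]butanal F2. VinylMgBr gives the allylic alcohol (3RS,4S)-5-methyl-4-[(1R,2S)-4-methyl-2-(2-methylprop-2-en-1-yl)cyclopent-3-en-1-yl]hex-1-en-3-ol F3 as a mixture of carbinol epimers. This electron-rich diene cyclises with Grubbs II (DCM, 40 °C) to (3aS,7RS,8S,8aR)-2,5-dimethyl-8-(propan-2-yl)-1,3a,4,7,8,8a-hexahydroazulen-7-ol F4. Dess–Martin oxidation converges both epimers on enone 15, where the route is rejoined.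

Step 20 (face selectivity of an epoxidation directed by a remote tertiary hydroxyl; a mixture or the β-epoxide is possible). The fallback is a two-step halohydrin route from 28 that puts oxygen on the face opposite to the one an undirected electrophile attacks. NBS in aqueous DME forms the bromonium ion on the more exposed β face and water opens it anti at the tertiary carbon, giving the bromohydrin (2R,3R,3aS,5R,7R,8S,8aS)-3-bromo-2,5-dihydroxy-2,5-dimethyl-8-(propan-2-yl)decahydroazulen-7-yl 3-(benzyloxy)-4-methoxybenzoate F5. K2CO3 in MeOH at 0 °C then closes the oxirane with inversion at C3 to give 29, where the route is rejoined.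

**Further compounds**
F1 | step 5 | (2S)-2-[(1R,2S)-4-(tert-butyldimethylsilyloxy)-2-(2-methylprop-2-en-1-yl)cyclopent-3-en-1-yl]-N-methoxy-N,3-dimethylbutanamide | CON(C)C(=O)[C@@H](C(C)C)[C@@H]1CC(O[Si](C)(C)C(C)(C)C)=C[C@H]1CC(C)=C
F2 | step 8 | (2S)-3-methyl-2-[(1R,2S)-4-methyl-2-(2-methylprop-2-en-1-yl)cyclopent-3-en-1-yl]butanal | O=C[C@@H](C(C)C)[C@@H]1CC(C)=C[C@H]1CC(C)=C
F3 | step 8 | (3RS,4S)-5-methyl-4-[(1R,2S)-4-methyl-2-(2-methylprop-2-en-1-yl)cyclopent-3-en-1-yl]hex-1-en-3-ol | C=CC(O)[C@@H](C(C)C)[C@@H]1CC(C)=C[C@H]1CC(C)=C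
F4 | step 8 | (3aS,7RS,8S,8aR)-2,5-dimethyl-8-(propan-2-yl)-1,3a,4,7,8,8a-hexahydroazulen-7-ol | OC1C=C(C)C[C@H]2[C@@H](CC(C)=C2)[C@@H]1C(C)C
F5 | step 20 | (2R,3R,3aS,5R,7R,8S,8aS)-3-bromo-2,5-dihydroxy-2,5-dimethyl-8-(propan-2-yl)decahydroazulen-7-yl 3-(benzyloxy)-4-methoxybenzoate | COc1ccc(C(=O)O[C@@H]2C[C@](C)(O)C[C@H]3[C@@H](C[C@@](C)(O)[C@@H]3Br)[C@@H]2C(C)C)cc1OCc1ccccc1
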